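The vessels are three closed, stirred flasks of solid substrate, alike but for their temperature, and each stands for 40 h.

| flask | solid substrate | temperature | remark | time |
|---|---|---|---|---|
| Wednesday's | 0.064 M | −12 °C | run made earlier |  |
| Tuesday's | 0.14 M | 15 °C | run made earlier |  |
| beta | 0.096 M | 0 °C |  | 40 h |
| theta | 0.096 M | −25 °C |  | 40 h |
| zeta | 0.096 M | 25 °C |  | 40 h |

| run | time / h | target / % | solid substrate / % |
|---|---|---|---|
| Wednesday's | 5.00 | 0.5 | 85.1 |
| Wednesday's | 10.0 | 0.6 | 78.3 |
| Wednesday's | 15.0 | 0.7 | 74.3 |
| Wednesday's | 25.0 | 2.6 | 67.8 |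
| Wednesday's | 50.0 | 5.0 | 52.3 |
| Wednesday's | 72.0 | 8.0 | 39.7 |
| Tuesday's | 3.00 | 0.4 | 93.0 |
| Tuesday's | 6.00 | 2.0 | 86.5 |
| Tuesday's | 10.0 | 2.9 | 77.9 |
| Tuesday's | 12.0 | 3.5 | 73.7 |
| Tuesday's | 15.0 | 4.9 | 67.1 |
| Tuesday's | 20.0 | 6.8 | 56.7 |

(standard deviation of a reading: 0.3 percentage points)

* the flask that comes out highest in amount of target, in percent of the solid substrate charged, or "all alike" when all lie within 1.5 percentage points (beta / theta / zeta / all alike)
* target at the end, in percent of the solid substrate charged, beta
* target at the end, in percent of the solid substrate charged, theta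
* target at the end, in percent of the solid substrate charged, zeta

- given per volume of solution although it is solid: solid substrate
- the numbers in the tables scatter by 0.3 percentage points (one standard deviation)
- at the start none of the solid substrate is in solution
- in a conversion other conformer counts as not yet reacted; third conformer counts as reacted
- what has only dissolved of solid substrate counts as not reacted

At the start each flask holds undissolved solid, and what matters is how long that solid lasts. In Tuesday's run it falls on a straight line, with twice as much lost by 20.0 h as by 10.0 h, at 3.03 mM h⁻¹. We call this the feed and read going into solution as the rate-limiting step of that run. Dividing the charge of 0.096 M by the feed gives 31.7 h, the emptying time, which is how long a charge lasts while solid leaves at the feed. At the cold end, Wednesday's run finishes at 0.367 mM h⁻¹, far slower than the feed, and at that pace the same charge would last 262 h.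

Joining the two ends, we expect zeta, warmer than Tuesday's run, to pass its emptying time before the end. It should then hold no solid, and its target should stand near Tuesday's share of solid lost, 15.7%. We expect theta and beta still to hold solid and still to be moving.

The forecast, reckoned its own way, names zeta highest: 11% (7% to 14%) for beta, 0.3% (0.1% to 1%) for theta and 16% (13% to 19%) for zeta, where “everything dissolves and reacts by about 32 h”.

The flasks give 9.98% in beta, 0.434% in theta and 15.1% in zeta, so zeta is highest, and the forecast's ranges hold all three.

    other conformer ⇌ third conformer (K = 0.700, k = 0.00400 min⁻¹, Ea = 90.0 kJ mol⁻¹, ΔH = −58.0 kJ mol⁻¹)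
    other conformer → isomer of the product (k = 7.90 × 10⁻⁴ min⁻¹, Ea = 83.0 kJ mol⁻¹)
    starting material → target (k = 0.00130 min⁻¹, Ea = 82.0 kJ mol⁻¹)
    starting material ⇌ other conformer (K = 2.40, k = 0.110 min⁻¹, Ea = 90.0 kJ mol⁻¹, ΔH = 27.0 kJ mol⁻¹)
    starting material → decomposition product (k = 2.10 × 10⁻⁶ min⁻¹, Ea = 108 kJ mol⁻¹)
    solid substrate ⇌ starting material, rate k6*(cs6 - [starting material]) while solid is left; crystals form when [starting material] > cs6 (solubility = 5.50 mM, k = 0.0110 min⁻¹)
    starting material ⇌ dormant form (K = 0.710, k = 0.00280 min⁻¹, Ea = 79.0 kJ mol⁻¹, ΔH = −22.0 kJ mol⁻¹)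
    third conformer → third product (k = 0.00360 min⁻¹, Ea = 89.0 kJ mol⁻¹)
    (constants at 0 °C)

Zeta has come to rest: its solid substrate stands at 0% at 40.0 h, and its target is 15.1% then and 15.1% at 400 h, ten times the time. The neighbour at 50 °C, with the same charge and so the same emptying time of 31.7 h, also ends with 0% of it, and with target at 9.09%. Beta has not come to rest: it still holds 33.2% solid substrate at 40.0 h, and by 400 h, ten times the time, its target reaches 19.6%, twice its value. Theta, with 88.3% solid substrate at 40.0 h, is still moving too, and by 400 h its target reaches 4.61%.

The runs stem from a simulated flask on assumed constants, and the scatter is random.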